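**Plan**

- Retrosynthesis: first the two O-protecting groups and the change C2–CH2CO2Me → C2–CH3 are taken back. Then both ring C–C bonds C2–C3 and C4–C5 of the oxane (O1, C2–C6; C7/C8 = chlorohydrin arm) are cut, which frees vinyl bromide (C3–C4 with its Br) and an acyclic carboxylic acid. Last, the enol-ether bond O1–C2 is cut into a ring A ynoate and an East tertiary alcohol.
- Enabling feature: in the oxane ring O1 lies between the fully substituted C2 and C6. C5 is a CH2 β to O1 (a free radical once CO2 is lost from it), C2 can be the oxygen-bearing β-carbon of a β-alkoxy enoate, and C3–C4 is a CHBr–CH2 unit.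
- Forward order: ring A is made first (mercury-induced cyclization of geranylacetic acid to the trans-fused lactone, Hg → Br) and the lactone carbonyl becomes C2 of the ynoate. The East alcohol comes from a Sharpless kinetic resolution, and oxa-Michael addition joins the halves. The radical annulation then closes the oxane, decarboxylation makes the C2 methyl, and one acid step frees both hydroxyls.
- Stereochemistry: the three ring A centres come from the chair–chair cyclization under a chiral ligand on mercury and retentive Hg → Br exchange. C6 and C7 come from the Sharpless step. C2 and C3 come from the chair-like 6-exo transition state of the key step, steered by C6.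

Key step: step 16

Assumption: the oxan-2-yl acetal carbon is an unresolved mixture of epimers (left undefined in the SMILES), and the enantiomer of the bis(oxazoline) ligand in step 2 is the one that leads to the (4aR,6R,8aR) lactone.

Step 1
Reactants: 1 geranyl bromide; 2 acetic acid
Product: 4 (4E)-5,9-dimethyldeca-4,8-dienoic acid, via dilithium acetate 3 (not isolated)
Conditions: LiN(iPr)2 (2.2 equiv), THF/HMPA, 0 °C; then 1, 0 °C to rt; aq HCl
Reagents that add atoms: none
Why: alkylation of the acetic acid dianion at the primary allylic carbon (SN2) should give the acid with the (E)-alkene of geranyl bromide unchanged, and no stereocentre is formed.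

Step 2
Reactants: 4 (4E)-5,9-dimethyldeca-4,8-dienoic acid
Product: 6 trans-fused lactone C6-mercury bromide, via lactone C6-mercury triflate 5 (not isolated)
Conditions: Hg(OTf)2 (1.1 equiv), 2,2'-(propane-2,2-diyl)bis(4-phenyl-4,5-dihydrooxazole) (single enantiomer, 1.2 equiv), CH2Cl2, −78 °C; then sat. aq NaBr
Reagents that add atoms: mercury bis(trifluoromethanesulfonate), [Hg+2].[O-]S(=O)(=O)C(F)(F)F.[O-]S(=O)(=O)C(F)(F)F; sodium bromide, [Na+].[Br-]
Why: mercury-induced cation–olefin (polyene) cyclization, in which the ligand-bound mercury salt should select one face of the terminal alkene, the chair–chair transition state with anti addition across the (E)-alkene fixes the trans ring fusion with equatorial mercury, and the carboxyl oxygen ends the cascade as the six-membered lactone.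

Step 3
Reactants: 6 trans-fused lactone C6-mercury bromide
Product: 7 (4aR,6R,8aR)-6-bromo-5,5,8a-trimethyloctahydro-2H-chromen-2-one
Conditions: Br2 (1.1 equiv), pyridine, O2 atmosphere, dark, 0 °C
Reagents that add atoms: bromine, BrBr
Why: bromodemercuration in pyridine under oxygen (polar SE2 path, radical chain suppressed) should replace mercury by bromine with retention and so give the equatorial secondary bromide of ring A.

Step 4
Reactants: 7 bromolactone
Product: 8 (4aR,6R,8aR)-6-bromo-5,5,8a-trimethyloctahydro-2H-chromen-2-ol (lactol)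
Conditions: iBu2AlH (1.1 equiv), CH2Cl2, −78 °C; Rochelle salt
Reagents that add atoms: none
Why: half-reduction of a lactone to the lactol at low temperature, at which the secondary bromide is inert to the aluminium hydride.

Step 5
Reactants: 8 lactol; 9 dimethyl (1-diazo-2-oxopropyl)phosphonate
Product: 10 (1R,2R,4R)-4-bromo-2-(but-3-yn-1-yl)-1,3,3-trimethylcyclohexan-1-ol
Conditions: K2CO3, MeOH, 0 °C to rt
Reagents that add atoms: none
Why: Seyferth–Gilbert homologation with the Ohira–Bestmann reagent acts on the open hydroxy-aldehyde form of the lactol and gives the terminal alkyne one carbon longer, the new carbon being the later C2 methyl group.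

Step 6
Reactants: 10 alkynol
Product: 11 triethylsilyl ether of 10
Conditions: Et3SiOTf, 2,6-lutidine, CH2Cl2, −78 to 0 °C
Reagents that add atoms: triethylsilyl trifluoromethanesulfonate, CC[Si](CC)(CC)OS(=O)(=O)C(F)(F)F
Why: silylation of a tertiary alcohol with a silyl triflate, needed so that this oxygen cannot add to the ynoate intramolecularly in step 13.

Step 7
Reactants: 11 silyl ether alkyne
Product: 13 methyl 5-(ring A)pent-2-ynoate, via lithium acetylide 12 (not isolated)
Conditions: LiN(iPr)2, THF, −78 °C; ClCO2Me, −78 to −20 °C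
Reagents that add atoms: methyl chloroformate, COC(=O)Cl
Why: C-acylation of a lithium acetylide with a chloroformate, the amide base at −78 °C being chosen so that the secondary bromide is not attacked.

Step 8
Reactants: 14 2-chloro-N-methoxy-N-methylacetamide; 15 isopropenylmagnesium bromide
Product: 16 1-chloro-3-methylbut-3-en-2-one
Conditions: THF, −78 to −20 °C; cold aq NH4Cl; used crude
Reagents that add atoms: none
Why: Weinreb ketone synthesis, in which the chelated tetrahedral intermediate prevents over-addition and the α-chloride is not displaced at low temperature.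

Step 9
Reactants: 16 chloro enone
Product: 17 racemic 1-chloro-3-methylbut-3-en-2-ol
Conditions: NaBH4, CeCl3·7H2O, MeOH, −78 °C; AcOH quench
Reagents that add atoms: none
Why: Luche reduction gives clean 1,2-reduction of the enone to the allylic alcohol.

Step 10
Reactants: 17 racemic allylic alcohol
Product: 18 (1S)-2-chloro-1-[(2S)-2-methyloxiran-2-yl]ethan-1-ol
Conditions: Ti(OiPr)4 (1.0 equiv), D-(−)-diisopropyl tartrate (1.2 equiv), t-BuOOH (0.6 equiv), 4 Å sieves, CH2Cl2, −20 °C; aq tartaric acid work-up
Reagents that add atoms: tert-butyl hydroperoxide, CC(C)(C)OO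
Why: Sharpless kinetic resolution, in which the (S)-alcohol is the fast-reacting enantiomer with the D-tartrate and is epoxidized on the face that gives the erythro (S,S)-epoxy alcohol, so that C6 and C7 are both set by the reagent while the (R)-alcohol stays behind.

Step 11
Reactants: 18 epoxy alcohol
Product: 19 oxan-2-yl acetal of 18
Conditions: 3,4-dihydro-2H-pyran, PPTS (cat.), CH2Cl2, 0 °C to rt
Reagents that add atoms: 3,4-dihydro-2H-pyran, C1=COCCC1
Why: acetal formation under a weak acid that the 2,2-disubstituted epoxide should tolerate, giving a group that cannot migrate under base and has no weak benzylic C–H for the radical step.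

Step 12
Reactants: 19 protected epoxide; 20 vinylmagnesium bromide
Product: 21 (2S,3S)-1-chloro-3-methyl-2-(oxan-2-yloxy)hex-5-en-3-ol
Conditions: 20 (3 equiv), CuI (10 mol%), THF, −40 to −20 °C; aq NH4Cl
Reagents that add atoms: none
Why: copper-catalysed Grignard opening of a 2,2-disubstituted epoxide at its CH2 carbon (C5) leaves the tertiary C6–O bond and its configuration untouched, and the vinyl group serves as the masked carboxyl group.

Step 13
Reactants: 21 East tertiary alcohol; 13 ring A ynoate
Product: 22 (E)-β-alkoxy enoate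
Conditions: KN(SiMe3)2 (0.2 equiv), THF, −78 to −30 °C; AcOH quench
Reagents that add atoms: none
Why: base-catalysed oxa-Michael addition of the tertiary alkoxide to the β-carbon of the alkynoate should give mainly the thermodynamically preferred (E) push–pull enoate, which is the radical acceptor for C2.

Step 14
Reactants: 22 β-alkoxy enoate
Product: 24 aldehyde, via vicinal diol 23 (not isolated)
Conditions: OsO4 (2 mol%), NaIO4 (4 equiv), 2,6-lutidine, dioxane/H2O, rt
Reagents that add atoms: sodium periodate (oxygen delivered through catalytic OsO4), [Na+].[O-]I(=O)(=O)=O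
Why: Lemieux–Johnson cleavage, in which OsO4 should dihydroxylate the monosubstituted alkene in preference to the hindered push–pull enoate and periodate cleaves the diol.

Step 15
Reactants: 24 aldehyde
Product: 25 carboxylic acid
Conditions: NaClO2, NaH2PO4, 2-methylbut-2-ene, t-BuOH/H2O, 0 °C
Reagents that add atoms: sodium chlorite, [Na+].[O-]Cl=O
Why: Pinnick oxidation under a weakly acidic buffer, which avoids β-elimination of the enol-ether oxygen and keeps the acetal.

Step 16
Reactants: 25 carboxylic acid; 26 vinyl bromide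
Product: 27 oxane methyl ester
Conditions: 9-mesitylacridine (10 mol%), vinyl bromide (about 30 equiv, condensed in), CH2Cl2, 405 nm LEDs, 15 °C, sealed tube
Reagents that add atoms: none
Why: Proposed new method: excitation of the hydrogen-bonded acid–acridine pair triggers proton-coupled electron transfer and loss of CO2 to give the primary radical at C5, which cannot close onto its own enoate (4-exo or 5-endo) and therefore adds to the CH2 end of vinyl bromide (C4–C5 bond); the α-bromoalkyl radical at C3 then closes onto the oxygen-bearing β-carbon C2 of the enoate (C2–C3 bond) and the α-ester radical is quenched by hydrogen back-transfer from the acridinyl radical. The closest known reaction types are the decarboxylative Giese addition under acridine photocatalysis and the 6-exo radical cyclization onto β-alkoxyacrylates, joined here as a radical [4+2] annulation with a simple halo-olefin. The oxane ring is closed in the 6-exo-trig mode through a chair-like transition state in which C6 carries its large acetal-bearing arm equatorial and its methyl axial. C3 is set with bromine pseudo-equatorial, and C2 is set with the ring A chain pseudo-equatorial and the CH–CO2Me carbon pseudo-axial, because the other rotamer about O1–C2 presses the chain against the fully substituted C6; both new centres are thus controlled by C6. The step needs attack of C5 on the unsubstituted carbon of vinyl bromide (secured by bromine stabilising the adduct radical), ring closure faster than telomerization or 1,5-hydrogen transfer (secured by the activated enoate and the high vinyl bromide concentration) and no loss of the C–Br bonds (secured because no tin or silyl radical and no strong reductant is present).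

Step 17
Reactants: 27 oxane methyl ester
Product: 28 oxane acetic acid
Conditions: Me3SnOH (5 equiv), 1,2-dichloroethane, 70 °C; dilute aq HCl wash
Reagents that add atoms: trimethyltin hydroxide, C[Sn](C)(C)O
Why: ester cleavage with Me3SnOH under nearly neutral conditions should avoid E2 loss of HBr and retro-oxa-Michael opening of the ring.

Step 18
Reactants: 28 oxane acetic acid
Product: 30 protected C2-methyl oxane, via thiohydroxamate ester 29 (not isolated)
Conditions: N-hydroxypyridine-2-thione, DCC, DMAP (cat.), CH2Cl2, dark, rt; then t-BuSH, visible light, rt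
Reagents that add atoms: none
Why: Barton decarboxylation, in which the thiohydroxamate ester fragments under light to the primary radical that is reduced by the thiol, so that CH2CO2H becomes the C2 methyl group without touching the C–Br and C–Cl bonds.

Step 19
Reactants: 30 protected C2-methyl oxane
Product: 31 target
Conditions: CSA (0.2 equiv), MeOH, 0 °C to rt
Reagents that add atoms: none
Why: acid-catalysed methanolysis removes the oxanyl acetal and the triethylsilyl ether in one operation, and under acid the chlorohydrin cannot close to an epoxide.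

**Compound list**

1 | geranyl bromide, (2E)-1-bromo-3,7-dimethylocta-2,6-diene | CC(C)=CCC/C(C)=C/CBr | starting material
2 | acetic acid | CC(=O)O | starting material
3 | dilithium acetate (acetic acid dianion) | [Li+].[Li+].[CH2-]C([O-])=O | intermediate
4 | (4E)-5,9-dimethyldeca-4,8-dienoic acid | CC(C)=CCC/C(C)=C/CCC(=O)O | intermediate
5 | [(4aR,6R,8aR)-5,5,8a-trimethyl-2-oxooctahydro-2H-chromen-6-yl]mercury trifluoromethanesulfonate | CC1(C)[C@H]([Hg]OS(=O)(=O)C(F)(F)F)CC[C@@]2(C)OC(=O)CC[C@H]12 | intermediate
6 | [(4aR,6R,8aR)-5,5,8a-trimethyl-2-oxooctahydro-2H-chromen-6-yl]mercury bromide | CC1(C)[C@H]([Hg]Br)CC[C@@]2(C)OC(=O)CC[C@H]12 | intermediate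
7 | (4aR,6R,8aR)-6-bromo-5,5,8a-trimethyloctahydro-2H-chromen-2-one | CC1(C)[C@H](Br)CC[C@@]2(C)OC(=O)CC[C@H]12 | intermediate
8 | (4aR,6R,8aR)-6-bromo-5,5,8a-trimethyloctahydro-2H-chromen-2-ol (both anomers) | CC1(C)[C@H](Br)CC[C@@]2(C)OC(O)CC[C@H]12 | intermediate
9 | dimethyl (1-diazo-2-oxopropyl)phosphonate | COP(=O)(OC)C(=[N+]=[N-])C(C)=O | starting material
10 | (1R,2R,4R)-4-bromo-2-(but-3-yn-1-yl)-1,3,3-trimethylcyclohexan-1-ol | CC1(C)[C@H](Br)CC[C@@](C)(O)[C@@H]1CCC#C | intermediate
11 | {[(1R,2R,4R)-4-bromo-2-(but-3-yn-1-yl)-1,3,3-trimethylcyclohexyl]oxy}triethylsilane | CC1(C)[C@H](Br)CC[C@@](C)(O[Si](CC)(CC)CC)[C@@H]1CCC#C | intermediate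
12 | lithium acetylide of 11 | CC1(C)[C@H](Br)CC[C@@](C)(O[Si](CC)(CC)CC)[C@@H]1CCC#[C-].[Li+] | intermediate
13 | methyl 5-{(1R,3R,6R)-3-bromo-2,2,6-trimethyl-6-[(triethylsilyl)oxy]cyclohexyl}pent-2-ynoate | CC1(C)[C@H](Br)CC[C@@](C)(O[Si](CC)(CC)CC)[C@@H]1CCC#CC(=O)OC | intermediate
14 | 2-chloro-N-methoxy-N-methylacetamide | CON(C)C(=O)CCl | starting material
15 | isopropenylmagnesium bromide | CC(=C)[Mg]Br | starting material
16 | 1-chloro-3-methylbut-3-en-2-one | CC(=C)C(=O)CCl | intermediate
17 | racemic 1-chloro-3-methylbut-3-en-2-ol | CC(=C)C(O)CCl | intermediate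
18 | (1S)-2-chloro-1-[(2S)-2-methyloxiran-2-yl]ethan-1-ol | C[C@]1(CO1)[C@H](O)CCl | intermediate
19 | 2-{(1S)-2-chloro-1-[(2S)-2-methyloxiran-2-yl]ethoxy}oxane (acetal epimers) | C[C@]1(CO1)[C@H](OC1CCCCO1)CCl | intermediate
20 | vinylmagnesium bromide | C=C[Mg]Br | starting material
21 | (2S,3S)-1-chloro-3-methyl-2-(oxan-2-yloxy)hex-5-en-3-ol | C=CC[C@](C)(O)[C@H](OC1CCCCO1)CCl | intermediate
22 | methyl (2E)-3-{[(2S,3S)-1-chloro-3-methyl-2-(oxan-2-yloxy)hex-5-en-3-yl]oxy}-5-{(1R,3R,6R)-3-bromo-2,2,6-trimethyl-6-[(triethylsilyl)oxy]cyclohexyl}pent-2-enoate | COC(=O)/C=C(\CC[C@@H]1C(C)(C)[C@H](Br)CC[C@@]1(C)O[Si](CC)(CC)CC)O[C@@](C)(CC=C)[C@H](OC1CCCCO1)CCl | intermediate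
23 | 5,6-diol from the terminal alkene of 22 | COC(=O)/C=C(\CC[C@@H]1C(C)(C)[C@H](Br)CC[C@@]1(C)O[Si](CC)(CC)CC)O[C@@](C)(CC(O)CO)[C@H](OC1CCCCO1)CCl | intermediate
24 | methyl (2E)-3-{[(2S,3S)-1-chloro-3-methyl-2-(oxan-2-yloxy)-5-oxopentan-3-yl]oxy}-5-{(1R,3R,6R)-3-bromo-2,2,6-trimethyl-6-[(triethylsilyl)oxy]cyclohexyl}pent-2-enoate | COC(=O)/C=C(\CC[C@@H]1C(C)(C)[C@H](Br)CC[C@@]1(C)O[Si](CC)(CC)CC)O[C@@](C)(CC=O)[C@H](OC1CCCCO1)CCl | intermediate
25 | (3S,4S)-5-chloro-3-{[(2E)-5-{(1R,3R,6R)-3-bromo-2,2,6-trimethyl-6-[(triethylsilyl)oxy]cyclohexyl}-1-methoxy-1-oxopent-2-en-3-yl]oxy}-3-methyl-4-(oxan-2-yloxy)pentanoic acid | COC(=O)/C=C(\CC[C@@H]1C(C)(C)[C@H](Br)CC[C@@]1(C)O[Si](CC)(CC)CC)O[C@@](C)(CC(=O)O)[C@H](OC1CCCCO1)CCl | intermediate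
26 | vinyl bromide (bromoethene) | C=CBr | starting material
27 | methyl 2-[(2R,3R,6S)-3-bromo-2-(2-{(1R,3R,6R)-3-bromo-2,2,6-trimethyl-6-[(triethylsilyl)oxy]cyclohexyl}ethyl)-6-[(1S)-2-chloro-1-(oxan-2-yloxy)ethyl]-6-methyloxan-2-yl]acetate | CC1(C)[C@H](Br)CC[C@@](C)(O[Si](CC)(CC)CC)[C@@H]1CC[C@]1(CC(=O)OC)O[C@](C)([C@H](OC2CCCCO2)CCl)CC[C@H]1Br | intermediate
28 | 2-[(2R,3R,6S)-3-bromo-2-(2-{(1R,3R,6R)-3-bromo-2,2,6-trimethyl-6-[(triethylsilyl)oxy]cyclohexyl}ethyl)-6-[(1S)-2-chloro-1-(oxan-2-yloxy)ethyl]-6-methyloxan-2-yl]acetic acid | CC1(C)[C@H](Br)CC[C@@](C)(O[Si](CC)(CC)CC)[C@@H]1CC[C@]1(CC(=O)O)O[C@](C)([C@H](OC2CCCCO2)CCl)CC[C@H]1Br | intermediate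
29 | 2-thioxopyridin-1(2H)-yl ester of 28 | CC1(C)[C@H](Br)CC[C@@](C)(O[Si](CC)(CC)CC)[C@@H]1CC[C@]1(CC(=O)ON2C=CC=CC2=S)O[C@](C)([C@H](OC2CCCCO2)CCl)CC[C@H]1Br | intermediate
30 | triethyl{[(1R,2R,4R)-4-bromo-2-(2-{(2S,3R,6S)-3-bromo-6-[(1S)-2-chloro-1-(oxan-2-yloxy)ethyl]-2,6-dimethyloxan-2-yl}ethyl)-1,3,3-trimethylcyclohexyl]oxy}silane | CC1(C)[C@H](Br)CC[C@@](C)(O[Si](CC)(CC)CC)[C@@H]1CC[C@]1(C)O[C@](C)([C@H](OC2CCCCO2)CCl)CC[C@H]1Br | intermediate
31 | (1R,2R,4R)-4-bromo-2-(2-{(2S,3R,6S)-3-bromo-6-[(1S)-2-chloro-1-hydroxyethyl]-2,6-dimethyloxan-2-yl}ethyl)-1,3,3-trimethylcyclohexan-1-ol | CC1(C)[C@H](Br)CC[C@@](C)(O)[C@@H]1CC[C@]1(C)O[C@](C)([C@H](O)CCl)CC[C@H]1Br | target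

**Step count and risks**

Total step count: 19. Longest linear sequence: 14 steps (steps 1–7, then 13–19); the East branch (steps 8–12) joins at step 13.

Steps most likely to fail:

1. Step 16 (new method). The α-bromo radical at C3 may add to further vinyl bromide (telomerization) instead of closing the ring. The C5 radical may also be lost by 1,5-hydrogen transfer from the allylic CH2 before it adds, and facial control at C2 may be poor. The fallback uses known chemistry, sets out from 22 and returns at 27. Hydroboration of the terminal alkene of 22 with 9-BBN and oxidation with NaBO3 should give the primary alcohol F1. Dess–Martin oxidation should give the aldehyde F2, and (PhO)3P/Br2 should convert it to the 1,1-dibromide F3. Treatment with (Me3Si)3SiH and Et3B/air should remove one bromine and generate the same C3 radical, which closes 6-exo onto C2 to give 27. The two ring bonds are then made in separate steps, C4–C5 already in step 12.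

2. Step 13. The hindered tertiary alkoxide may fail to add to the β-substituted ynoate, or the base may isomerize the ynoate to the allenoate and cause side reactions. The fallback sets out from 11 and 21 and returns at 22. The lithium acetylide of 11 is acylated with trichloroacetic anhydride to give the alkynyl trichloromethyl ketone F4, a much stronger acceptor. Alcohol 21 should add to it under catalytic DABCO to give the β-alkoxy trichloromethyl enone F5. Haloform-type cleavage with K2CO3 in MeOH should then turn the trichloroacetyl group into the methyl ester 22.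

3. Step 2. The ligand-bound mercury salt may give insufficient enantio-induction, or the cation may lose a proton instead of being captured by the carboxyl group. The fallback sets out from 4 and returns at 7. Cyclization of 4 with Et2SBr·SbCl5Br in MeNO2 at −25 °C should give the racemic bromolactone F6 directly. Opening with (S)-1-phenylethylamine and AlMe3 should give two diastereomeric hydroxy amides, from which the hydroxy amide F7 of the (4aR,6R,8aR) series is separated by chromatography or crystallization. Heating F7 with aq H2SO4 in dioxane should close it back to 7.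

Further compounds
F1 | step 16 | methyl (2E)-3-{[(2S,3S)-1-chloro-6-hydroxy-3-methyl-2-(oxan-2-yloxy)hexan-3-yl]oxy}-5-{(1R,3R,6R)-3-bromo-2,2,6-trimethyl-6-[(triethylsilyl)oxy]cyclohexyl}pent-2-enoate | COC(=O)/C=C(\CC[C@@H]1C(C)(C)[C@H](Br)CC[C@@]1(C)O[Si](CC)(CC)CC)O[C@@](C)(CCCO)[C@H](OC1CCCCO1)CCl
F2 | step 16 | methyl (2E)-3-{[(2S,3S)-1-chloro-3-methyl-2-(oxan-2-yloxy)-6-oxohexan-3-yl]oxy}-5-{(1R,3R,6R)-3-bromo-2,2,6-trimethyl-6-[(triethylsilyl)oxy]cyclohexyl}pent-2-enoate | COC(=O)/C=C(\CC[C@@H]1C(C)(C)[C@H](Br)CC[C@@]1(C)O[Si](CC)(CC)CC)O[C@@](C)(CCC=O)[C@H](OC1CCCCO1)CCl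
F3 | step 16 | methyl (2E)-3-{[(2S,3S)-6,6-dibromo-1-chloro-3-methyl-2-(oxan-2-yloxy)hexan-3-yl]oxy}-5-{(1R,3R,6R)-3-bromo-2,2,6-trimethyl-6-[(triethylsilyl)oxy]cyclohexyl}pent-2-enoate | COC(=O)/C=C(\CC[C@@H]1C(C)(C)[C@H](Br)CC[C@@]1(C)O[Si](CC)(CC)CC)O[C@@](C)(CCC(Br)Br)[C@H](OC1CCCCO1)CCl
F4 | step 13 | 1,1,1-trichloro-6-{(1R,3R,6R)-3-bromo-2,2,6-trimethyl-6-[(triethylsilyl)oxy]cyclohexyl}hex-3-yn-2-one | CC1(C)[C@H](Br)CC[C@@](C)(O[Si](CC)(CC)CC)[C@@H]1CCC#CC(=O)C(Cl)(Cl)Cl
F5 | step 13 | (3E)-1,1,1-trichloro-4-{[(2S,3S)-1-chloro-3-methyl-2-(oxan-2-yloxy)hex-5-en-3-yl]oxy}-6-{(1R,3R,6R)-3-bromo-2,2,6-trimethyl-6-[(triethylsilyl)oxy]cyclohexyl}hex-3-en-2-one | ClC(Cl)(Cl)C(=O)/C=C(\CC[C@@H]1C(C)(C)[C@H](Br)CC[C@@]1(C)O[Si](CC)(CC)CC)O[C@@](C)(CC=C)[C@H](OC1CCCCO1)CCl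
F6 | step 2 | racemic trans-fused 6-bromo-5,5,8a-trimethyloctahydro-2H-chromen-2-one | CC1(C)[C@H](Br)CC[C@@]2(C)OC(=O)CC[C@H]12.CC1(C)[C@@H](Br)CC[C@]2(C)OC(=O)CC[C@@H]12
F7 | step 2 | 3-[(1R,3R,6R)-3-bromo-6-hydroxy-2,2,6-trimethylcyclohexyl]-N-[(1S)-1-phenylethyl]propanamide | CC1(C)[C@H](Br)CC[C@@](C)(O)[C@@H]1CCC(=O)N[C@@H](C)c1ccccc1
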